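**Assumption:** the SMILES is read literally, so H-5 and the C10 methyl are cis (cis-decalin; 4R,5S,9S,10R; 13Z). Labdane numbering is used for atoms throughout. Compounds 1 and 11 are taken as catalogue compounds.

## Retrosynthetic overview
1. The target comes from acetylation of a C4 hydroxymethyl ketone. That ketone arises by semipinacol ring expansion of an α-hydroxy epoxide, in which C5 shifts from C3 to C4 and a cis-hydrindane becomes the cis-decalin (C4–C5 bond, C4 quaternary centre, C3 ketone).
2. The epoxy alcohol comes from isopropenyl addition and OH-directed epoxidation on a cis-hydrindan-1-one that already carries C5, C9, C10, the 8(17)-methylene and the Z side chain.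
3. The hydrindanone comes from an enantioselective intramolecular allylsilane conjugate addition (C9–C10 bond) of a 2-alkyl-3-methylcyclopentenone.
4. The open chain comes from two Negishi couplings (C9–C11, then C5–C6) around a linchpin made by carbocupration of 4-bromobut-1-yne. The Z-configured C6 acid unit comes from a six-membered lactone.
5. Ring order: five-membered ring (bought), then ring B, then ring A (five to six) last.

## Route

**Step 1**
Reactants: 1 4-methyl-5,6-dihydro-2H-pyran-2-one
Product: 3 methyl (Z)-5-iodo-3-methylpent-2-enoate, via silyl ester 2 (not isolated)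
Conditions: TMSI (1.05 equiv), CH2Cl2, 0 °C → rt; then MeOH, rt
Reagents that add atoms: iodotrimethylsilane C[Si](C)(C)I; methanol CO
Why: Silyl iodide lactone cleavage (O-silylation, then SN2 attack of iodide on the O–CH2 carbon) followed by methanolysis of the silyl ester leaves the C=C bond untouched, so the Z geometry enforced by the ring (C12 cis to the carboxyl carbon) is carried over.

**Step 2**
Reactants: 4 4-bromobut-1-yne; 5 (trimethylsilyl)methylmagnesium chloride
Product: 8 [(2Z)-4-bromo-2-(iodomethylidene)butyl]trimethylsilane, via silylmethylcopper 6 (not isolated), via vinylcopper 7 (not isolated)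
Conditions: 5, CuBr·SMe2, Et2O/SMe2, −40 °C; 4, −40 → −10 °C; I2, THF, −60 → 0 °C
Reagents that add atoms: iodine II
Why: In this Normant carbocupration the organocopper adds syn and regioselectively (CH2SiMe3 to the internal carbon, Cu to the terminal carbon) and iodinolysis goes with retention, so CH2SiMe3 and I end up cis (Z), while the alkyl bromide is inert to RCu·MgX2 in ether.

**Step 3**
Reactants: 3 methyl (Z)-5-iodo-3-methylpent-2-enoate; 8 [(2Z)-4-bromo-2-(iodomethylidene)butyl]trimethylsilane
Product: 10 methyl (2Z,6Z)-9-bromo-3-methyl-7-[(trimethylsilyl)methyl]nona-2,6-dienoate, via alkylzinc iodide 9 (not isolated)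
Conditions: 3, Zn dust, LiCl, THF, 30 °C; decanted onto 8, Pd(PPh3)4 (3 mol %), THF, rt
Reagents that add atoms: none
Why: Zinc insertion into the primary iodide and Negishi sp3–sp2 coupling keep both alkene geometries, and the ester, allylsilane and primary bromide do not react with an alkylzinc halide or with zerovalent palladium under these conditions.

**Step 4**
Reactants: 10 methyl (2Z,6Z)-9-bromo-3-methyl-7-[(trimethylsilyl)methyl]nona-2,6-dienoate; 11 2-bromo-3-methylcyclopent-2-en-1-one
Product: 13 methyl (2Z,6Z)-3-methyl-9-(2-methyl-5-oxocyclopent-1-en-1-yl)-7-[(trimethylsilyl)methyl]nona-2,6-dienoate, via alkylzinc bromide 12 (not isolated)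
Conditions: 10, Zn dust, I2 (5 mol %), DMA, 70 °C; 11, Pd(OAc)2 (3 mol %), SPhos (6 mol %), THF/DMA, 40 °C
Reagents that add atoms: none
Why: In this Negishi coupling of an α-bromoenone the homoallylic zinc bromide tolerates ketone and ester, and the bulky biaryl phosphine drives reductive elimination to the tetrasubstituted enone ahead of β-hydride elimination.

**Step 5**
Reactants: 13 methyl (2Z,6Z)-3-methyl-9-(2-methyl-5-oxocyclopent-1-en-1-yl)-7-[(trimethylsilyl)methyl]nona-2,6-dienoate
Product: 16 (Z)-3-methyl-5-[(3aR,4S,7aS)-3a-methyl-5-methylidene-1-oxooctahydro-1H-inden-4-yl]pent-2-enoic acid, via silyl enol ether 14 (not isolated), via keto ester 15 (not isolated)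
Conditions: chiral imidodiphosphorimidate Brønsted acid (IDPi) built from two 3,3′-bis[3,5-bis(trifluoromethyl)phenyl]-BINOL units with N-triflyl groups (5 mol %, antipode fixed by screening), methallyl-SiMe3 (10 mol %, initiator), toluene, −60 °C; then LiOH, THF/MeOH/H2O, 45 °C; 1 M HCl
Reagents that add atoms: lithium hydroxide [Li+].[OH-]
Why: Proposed new method: this is a catalytic asymmetric intramolecular Hosomi–Sakurai conjugate allylation under silylium/chiral-counteranion catalysis, in which the IDPi acid is silylated in situ, Me3Si+ binds the enone oxygen, the silyloxyallyl cation sits inside the confined chiral anion, C9 of the allylsilane attacks C10 through a chair-like six-membered transition state (side chain equatorial, so H-9 ends anti to the C10 methyl), and loss of Me3Si+ from C17 unveils the 8(17)-methylene and carries the chain, so the anion selects the enone face (C10 R, C9 S) while the step forms the C9–C10 bond and ring B; LiOH then cleaves the silyl enol ether and the methyl ester and equilibrates C5 to the more stable cis-hydrindanone (H-5 cis to the C10 methyl, the minor trans epimer being recyclable); the closest known reaction types are the racemic Lewis-acid intramolecular Sakurai cyclisation of enone allylsilanes and IDPi-catalysed asymmetric Mukaiyama–Michael additions and aldehyde allylations.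

**Step 6**
Reactants: 16 (Z)-3-methyl-5-[(3aR,4S,7aS)-3a-methyl-5-methylidene-1-oxooctahydro-1H-inden-4-yl]pent-2-enoic acid; 17 isopropenylmagnesium bromide
Product: 18 (Z)-5-[(1R,3aR,4S,7aS)-1-hydroxy-3a-methyl-5-methylidene-1-(prop-1-en-2-yl)octahydro-1H-inden-4-yl]-3-methylpent-2-enoic acid
Conditions: 17 (3.5 equiv), LaCl3·2LiCl (1.1 equiv), THF, −20 → 0 °C; aq NH4Cl, citric acid to pH 4
Reagents that add atoms: none
Why: In this lanthanide-assisted Grignard 1,2-addition the first equivalent only deprotonates the acid (the carboxylate and its enoate stay inert), and attack on the convex β face of the cis-hydrindanone, anti to C6 and C9, gives 3β-isopropenyl/3α-OH (C3 R).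

**Step 7**
Reactants: 18 (Z)-5-[(1R,3aR,4S,7aS)-1-hydroxy-3a-methyl-5-methylidene-1-(prop-1-en-2-yl)octahydro-1H-inden-4-yl]-3-methylpent-2-enoic acid
Product: 19 (Z)-5-{(1R,3aR,4S,7aS)-1-hydroxy-3a-methyl-5-methylidene-1-[(2S)-2-methyloxiran-2-yl]octahydro-1H-inden-4-yl}-3-methylpent-2-enoic acid
Conditions: VO(acac)2 (5 mol %), t-BuOOH (1.5 equiv, decane), toluene, 0 °C → rt
Reagents that add atoms: tert-butyl hydroperoxide CC(C)(C)OO
Why: In this vanadium-catalysed hydroxyl-directed epoxidation only the allylic alkene is reached by the vanadate-bound peroxide, and in the favoured transition state (O–C3–C4=CH2 near 45°, small C2 next to the vinylic methyl to limit A(1,2) strain, bulky C5 perpendicular and anti to the oxidant) oxygen is delivered to the face opposite C5, giving the (S)-oxirane.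

**Step 8**
Reactants: 19 (Z)-5-{(1R,3aR,4S,7aS)-1-hydroxy-3a-methyl-5-methylidene-1-[(2S)-2-methyloxiran-2-yl]octahydro-1H-inden-4-yl}-3-methylpent-2-enoic acid
Product: 21 (Z)-5-[(1S,4aS,5R,8aR)-5-(acetoxymethyl)-5,8a-dimethyl-2-methylidene-6-oxodecahydronaphthalen-1-yl]-3-methylpent-2-enoic acid, via hydroxy ketone 20 (not isolated)
Conditions: ZnBr2 (0.5 equiv), CH2Cl2, 0 °C → rt; then Ac2O, pyridine, DMAP (cat.), 0 °C; aq NaHCO3 (cleaves any mixed anhydride), then pH 3
Reagents that add atoms: acetic anhydride CC(=O)OC(C)=O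
Why: In this semipinacol rearrangement (1,2-alkyl shift with ring expansion) ZnBr2 opens the epoxide at tertiary C4 while the antiperiplanar, more substituted C5 migrates from C3 to C4 with retention at C5 and inversion at C4, which gives the C3 ketone, six-membered ring A, the cis A/B fusion and 4β-CH3/4α-CH2OH (C4 R), and Ac2O then esterifies the primary alcohol.

## Compound list
1 | 4-methyl-5,6-dihydro-2H-pyran-2-one | CC1=CC(=O)OCC1 | starting material
2 | trimethylsilyl (Z)-5-iodo-3-methylpent-2-enoate | ICC/C(C)=C\C(=O)O[Si](C)(C)C | intermediate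
3 | methyl (Z)-5-iodo-3-methylpent-2-enoate | ICC/C(C)=C\C(=O)OC | intermediate
4 | 4-bromobut-1-yne | C#CCCBr | starting material
5 | (trimethylsilyl)methylmagnesium chloride | C[Si](C)(C)C[Mg]Cl | starting material
6 | (trimethylsilyl)methylcopper | C[Si](C)(C)C[Cu] | intermediate
7 | (Z)-4-bromo-2-[(trimethylsilyl)methyl]but-1-enylcopper | C[Si](C)(C)C/C(CCBr)=C\[Cu] | intermediate
8 | [(2Z)-4-bromo-2-(iodomethylidene)butyl]trimethylsilane | C[Si](C)(C)C/C(CCBr)=C\I | intermediate
9 | [(3Z)-5-methoxy-3-methyl-5-oxopent-3-en-1-yl]zinc iodide | I[Zn]CC/C(C)=C\C(=O)OC | intermediate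
10 | methyl (2Z,6Z)-9-bromo-3-methyl-7-[(trimethylsilyl)methyl]nona-2,6-dienoate | C[Si](C)(C)C/C(CCBr)=C\CC/C(C)=C\C(=O)OC | intermediate
11 | 2-bromo-3-methylcyclopent-2-en-1-one | CC1=C(Br)C(=O)CC1 | starting material
12 | alkylzinc bromide from 10 (C6–ZnBr) | Br[Zn]CC/C(C[Si](C)(C)C)=C/CC/C(C)=C\C(=O)OC | intermediate
13 | methyl (2Z,6Z)-3-methyl-9-(2-methyl-5-oxocyclopent-1-en-1-yl)-7-[(trimethylsilyl)methyl]nona-2,6-dienoate | O=C1CCC(C)=C1CC/C(C[Si](C)(C)C)=C/CC/C(C)=C\C(=O)OC | intermediate
14 | methyl (Z)-3-methyl-5-[(3aR,4S)-3a-methyl-5-methylidene-1-(trimethylsilyloxy)-3,3a,4,5,6,7-hexahydro-2H-inden-4-yl]pent-2-enoate | C=C1CCC2=C(O[Si](C)(C)C)CC[C@]2(C)[C@H]1CC/C(C)=C\C(=O)OC | intermediate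
15 | methyl (Z)-3-methyl-5-[(3aR,4S,7aS)-3a-methyl-5-methylidene-1-oxooctahydro-1H-inden-4-yl]pent-2-enoate | C=C1CC[C@H]2[C@](C)(CCC2=O)[C@H]1CC/C(C)=C\C(=O)OC | intermediate
16 | (Z)-3-methyl-5-[(3aR,4S,7aS)-3a-methyl-5-methylidene-1-oxooctahydro-1H-inden-4-yl]pent-2-enoic acid | C=C1CC[C@H]2[C@](C)(CCC2=O)[C@H]1CC/C(C)=C\C(=O)O | intermediate
17 | isopropenylmagnesium bromide | C=C(C)[Mg]Br | starting material
18 | (Z)-5-[(1R,3aR,4S,7aS)-1-hydroxy-3a-methyl-5-methylidene-1-(prop-1-en-2-yl)octahydro-1H-inden-4-yl]-3-methylpent-2-enoic acid | C=C1CC[C@H]2[C@](C)(CC[C@]2(O)C(C)=C)[C@H]1CC/C(C)=C\C(=O)O | intermediate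
19 | (Z)-5-{(1R,3aR,4S,7aS)-1-hydroxy-3a-methyl-5-methylidene-1-[(2S)-2-methyloxiran-2-yl]octahydro-1H-inden-4-yl}-3-methylpent-2-enoic acid | C=C1CC[C@H]2[C@](C)(CC[C@]2(O)[C@]3(C)CO3)[C@H]1CC/C(C)=C\C(=O)O | intermediate
20 | (Z)-5-[(1S,4aS,5R,8aR)-5-(hydroxymethyl)-5,8a-dimethyl-2-methylidene-6-oxodecahydronaphthalen-1-yl]-3-methylpent-2-enoic acid | C=C1CC[C@H]2[C@](C)(CCC(=O)[C@@]2(C)CO)[C@H]1CC/C(C)=C\C(=O)O | intermediate
21 | (Z)-5-[(1S,4aS,5R,8aR)-5-(acetoxymethyl)-5,8a-dimethyl-2-methylidene-6-oxodecahydronaphthalen-1-yl]-3-methylpent-2-enoic acid | C=C1CC[C@H]2[C@](C)(CCC(=O)[C@@]2(C)COC(C)=O)[C@H]1CC/C(C)=C\C(=O)O | target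

## Step count
Total steps: 8. Longest linear sequence: 7 (steps 2 to 8, from 4 to 21).

## Steps most likely to fail

**Step 5 (the new step).** The risks are low enantioselectivity, 1,2-attack at C3 instead of C10, and protodesilylation. The fallback uses known chemistry, sets out from 13 and comes back at 15.
- EtAlCl2 in CH2Cl2 at −78 °C brings about the racemic intramolecular Sakurai cyclisation.
- After K2CO3/MeOH equilibration this gives 15 together with its mirror image, the enantiomeric keto ester F1.
- (S)-N,S-dimethyl-S-phenylsulfoximine is deprotonated with n-BuLi to the lithiated sulfoximine F2, which adds to the ketone at −78 °C.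
- The two diastereomers, the β-hydroxysulfoximine of 15 F3 and the β-hydroxysulfoximine of the mirror-image ketone F4, are separated on silica.
- Thermolysis of F3 in refluxing toluene returns enantiopure 15, which goes through the LiOH stage to 16.

**Step 2.** The silylmethylcopper may add sluggishly or with imperfect regiocontrol to the functionalised alkyne. The fallback sets out from 4 and 5 and comes back at 8.
- BBr3 adds syn to 4 to give the dibromo(alkenyl)borane F5, which pinacol converts into the (Z)-β-bromoalkenyl pinacol boronate F6.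
- Compound 5 and ZnCl2 give (trimethylsilyl)methylzinc chloride F7, which is coupled at the C–Br bond with PdCl2(DPEphos). The coupling goes with retention and gives the allylsilane alkenylboronate F8.
- I2/NaOH replaces boron by iodine with retention to give 8.

**Step 8.** The Lewis acid may isomerise the 8(17)-alkene, C2 may migrate instead of C5, or the β-hydroxy ketone may suffer retro-aldol loss. The fallback sets out from 19 and comes back at 21.
- Al(OiPr)3 in i-PrOH/THF effects the tandem semipinacol shift and Meerwein–Ponndorf–Verley reduction under non-acidic conditions, giving the 3β,18-diol F9.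
- One equivalent of AcCl with collidine at −78 °C acetylates only the primary alcohol, giving the 3β-hydroxy monoacetate F10.
- Dess–Martin periodinane oxidises C3–OH to the ketone 21.

## Further compounds
F1 | step 5 | methyl (Z)-3-methyl-5-[(3aS,4R,7aR)-3a-methyl-5-methylidene-1-oxooctahydro-1H-inden-4-yl]pent-2-enoate | C=C1CC[C@@H]2[C@@](C)(CCC2=O)[C@@H]1CC/C(C)=C\C(=O)OC
F2 | step 5 | lithiated (S)-N,S-dimethyl-S-phenylsulfoximine | [Li]C[S@@](=O)(=NC)c1ccccc1
F3 | step 5 | β-hydroxysulfoximine from 15 (3α-OH, 3β-CH2S) | C=C1CC[C@H]2[C@](C)(CC[C@]2(O)C[S@@](=O)(=NC)c3ccccc3)[C@H]1CC/C(C)=C\C(=O)OC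
F4 | step 5 | β-hydroxysulfoximine from F1 | C=C1CC[C@@H]2[C@@](C)(CC[C@@]2(O)C[S@@](=O)(=NC)c3ccccc3)[C@@H]1CC/C(C)=C\C(=O)OC
F5 | step 2 | dibromo[(1Z)-2,4-dibromobut-1-en-1-yl]borane | BrCC/C(Br)=C/B(Br)Br
F6 | step 2 | 2-[(1Z)-2,4-dibromobut-1-en-1-yl]-4,4,5,5-tetramethyl-1,3,2-dioxaborolane | BrCC/C(Br)=C/B1OC(C)(C)C(C)(C)O1
F7 | step 2 | (trimethylsilyl)methylzinc chloride | C[Si](C)(C)C[Zn]Cl
F8 | step 2 | 2-{(1Z)-4-bromo-2-[(trimethylsilyl)methyl]but-1-en-1-yl}-4,4,5,5-tetramethyl-1,3,2-dioxaborolane | C[Si](C)(C)C/C(CCBr)=C\B1OC(C)(C)C(C)(C)O1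
F9 | step 8 | (Z)-5-[(1S,4aS,5R,6S,8aR)-6-hydroxy-5-(hydroxymethyl)-5,8a-dimethyl-2-methylidenedecahydronaphthalen-1-yl]-3-methylpent-2-enoic acid | C=C1CC[C@H]2[C@](C)(CC[C@H](O)[C@@]2(C)CO)[C@H]1CC/C(C)=C\C(=O)O
F10 | step 8 | (Z)-5-[(1S,4aS,5R,6S,8aR)-5-(acetoxymethyl)-6-hydroxy-5,8a-dimethyl-2-methylidenedecahydronaphthalen-1-yl]-3-methylpent-2-enoic acid | C=C1CC[C@H]2[C@](C)(CC[C@H](O)[C@@]2(C)COC(C)=O)[C@H]1CC/C(C)=C\C(=O)O
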